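**Strategy.** Ring B is disconnected across B5–B6 and B3–B4. Its hydroxyls on B2 and B4 are 1,3-related, the ether-bearing B1 is alpha to B2 and the chain-bearing B6 is beta to it, so ring B is a masked cyclohexane-1,3-dione. A single Michael–Claisen annulation of dimethyl malonate onto a macrocyclic enone therefore builds ring B with its complete oxygen pattern, the hindered B1–O bond being in place beforehand. The precursor is a 20-membered (Z)-alpha-aryloxy enone in which ring A, as its methyl ether, is tied through its ether oxygen to the acetyl-bearing alkene carbon B1 and through fourteen methylenes to the alkene CH B6; an intramolecular Horner–Wadsworth–Emmons reaction closes it.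

Key step: step 9

Labels: ring B carries the ether oxygen on B1, OH on B2 and B4, H on B3 and B5, and the chain on B6. Ring A carries its hydroxyl, the chain terminus and the ether oxygen on alternate carbons, each meta to the other two. The chain is fourteen CH2 groups running from B6 to ring A.

Assumption: the cyclohexane-1,3-diones formed in steps 9 and 10 are drawn as diketo forms although they should exist largely as enols and as diastereomer mixtures. The macrocyclic enone is drawn as its Z isomer, and any E isomer would serve equally because the alkene is consumed in the key step.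

**Step 1**
Reactants: 1 ω-pentadecalactone
Product: 3 methyl 15-bromopentadecanoate, via 15-bromopentadecanoic acid 2 (not isolated)
Conditions: 33% HBr/AcOH, H2SO4 (cat.), 60 °C; evaporate; then MeOH, H2SO4 (cat.), reflux
Reagents that add atoms: hydrogen bromide (Br); methanol (CO)
Why: Acid-mediated alkyl–oxygen cleavage of the lactone by bromide gives the ω-bromo acid, which Fischer esterification converts into the methyl ester.

**Step 2**
Reactants: 4 3-bromo-5-methoxyphenol
Product: 5 1-bromo-3-methoxy-5-(methoxymethoxy)benzene
Conditions: MOMCl, iPr2NEt, CH2Cl2, 0 °C to rt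
Reagents that add atoms: chloromethyl methyl ether (COCCl)
Why: O-alkylation of the phenol by the reactive α-chloro ether (Williamson type) gives a MOM acetal that is inert to organozinc reagents and to hydride.

**Step 3**
Reactants: 3 methyl 15-bromopentadecanoate; 5 1-bromo-3-methoxy-5-(methoxymethoxy)benzene
Product: 7 methyl 15-[3-methoxy-5-(methoxymethoxy)phenyl]pentadecanoate, via (15-methoxy-15-oxopentadecyl)zinc bromide 6 (not isolated)
Conditions: 3, Zn dust, I2 (5 mol%), DMA, 80 °C; then 5, Pd(OAc)2 (2 mol%), SPhos (4 mol%), THF, rt to 50 °C
Reagents that add atoms: none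
Why: Negishi coupling, in which zerovalent palladium formed in situ inserts into the aryl bromide, the primary alkylzinc transmetalates and the bulky biarylphosphine makes reductive elimination outrun β-hydride elimination, with ester and MOM ether tolerated.

**Step 4**
Reactants: 7 methyl 15-[3-methoxy-5-(methoxymethoxy)phenyl]pentadecanoate
Product: 8 15-[3-methoxy-5-(methoxymethoxy)phenyl]pentadecanal
Conditions: iBu2AlH (1.1 equiv), CH2Cl2, −78 °C; MeOH quench, aq. potassium sodium tartrate
Reagents that add atoms: none
Why: Half-reduction of the methyl ester, since the aluminium hemiacetal formed by hydride addition persists at −78 °C and releases the aldehyde only on work-up.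

**Step 5**
Reactants: 8 15-[3-methoxy-5-(methoxymethoxy)phenyl]pentadecanal
Product: 9 3-(15,15-dimethoxypentadecyl)-5-methoxyphenol
Conditions: HC(OMe)3 (3 equiv), HCl (1.25 M in MeOH, 0.3 equiv), MeOH, 0 to 40 °C; then NaHCO3
Reagents that add atoms: trimethyl orthoformate (COC(OC)OC); methanol (CO)
Why: Anhydrous acid in methanol acetalises the aldehyde and at the same time methanolyses the aryl MOM acetal, so the phenol is freed and the aldehyde masked in one operation.

**Step 6**
Reactants: 9 3-(15,15-dimethoxypentadecyl)-5-methoxyphenol; 10 dimethyl (1-diazo-2-oxopropyl)phosphonate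
Product: 11 dimethyl {1-[3-(15,15-dimethoxypentadecyl)-5-methoxyphenoxy]-2-oxopropyl}phosphonate (racemic)
Conditions: Rh2(OAc)4 (2 mol%), toluene, 80 °C, slow addition of 10
Reagents that add atoms: none
Why: Rhodium carbenoid O–H insertion, in which the electrophilic carbenoid is captured by the phenol oxygen and proton transfer within the oxonium ylide gives the α-aryloxy β-ketophosphonate, whose new centre is racemic and disappears in step 8.

**Step 7**
Reactants: 11 dimethyl {1-[3-(15,15-dimethoxypentadecyl)-5-methoxyphenoxy]-2-oxopropyl}phosphonate
Product: 12 dimethyl {1-[3-methoxy-5-(15-oxopentadecyl)phenoxy]-2-oxopropyl}phosphonate (racemic)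
Conditions: 1 M HCl, THF, rt
Reagents that add atoms: water (O)
Why: Acid-catalysed acetal hydrolysis through the oxocarbenium ion, which leaves the β-ketophosphonate and the aryl ethers untouched.

**Step 8**
Reactants: 12 dimethyl {1-[3-methoxy-5-(15-oxopentadecyl)phenoxy]-2-oxopropyl}phosphonate
Product: 13 macrocyclic (Z)-α-aryloxy enone (20-membered ring; ring A is bridged from its ether oxygen through C(COCH3)=CH and fourteen CH2 groups to its chain-bearing carbon; ether oxygen and chain cis on the alkene)
Conditions: K2CO3, 18-crown-6, toluene, 65 °C, syringe-pump addition to 1 mM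
Reagents that add atoms: none
Why: Intramolecular Horner–Wadsworth–Emmons olefination of the stabilised phosphonate anion with the aldehyde, where high dilution favours closure of the unstrained 20-membered ring and the acetyl group is expected to end up trans to the chain.

**Step 9**
Reactants: 13 macrocyclic (Z)-α-aryloxy enone; 14 dimethyl malonate
Product: 15 macrocycle-fused methyl 2-alkyl-3-aryloxy-4,6-dioxocyclohexane-1-carboxylate (ring B: OAr and H on B1, C=O at B2, H2 on B3, C=O at B4, CO2Me and H on B5, chain and H on B6; diastereomer mixture)
Conditions: NaOMe (3 equiv), MeOH/THF, 65 °C; then 1 M HCl, 0 °C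
Reagents that add atoms: none
Why: Proposed new method: sodium dimethyl malonate adds reversibly to the beta carbon B6, proton exchange gives the methyl ketone enolate, and its carbon B3 attacks a malonate ester carbonyl (B4) with loss of methoxide, the irreversible deprotonation of the new 1,3-dione pulling the equilibria forward. The closest known reaction type is the Michael–Claisen annulation of alkyl enones with malonates to cyclohexane-1,3-diones (the dimedone synthesis), here extended to an α-aryloxy enone, whose aryloxy group should weaken the acceptor only moderately because the aryl ring competes for the oxygen lone pair. Ring B closes by a 6-(enolendo)-exo-trig Claisen acylation of enolate carbon B3 onto ester carbon B4. Three sp3 centres arise (B1, B5, B6) without external control, B1 and B5 can equilibrate under methoxide, and all three are erased in step 11, so no lasting stereocentre is set. The step needs 1,4- over 1,2-addition, which the soft stabilised nucleophile under reversible conditions secures, and closure from the methyl carbon, which is secured because the other enolisable position B1 could close only a four-membered ring.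

**Step 10**
Reactants: 15 macrocycle-fused methyl 2-alkyl-3-aryloxy-4,6-dioxocyclohexane-1-carboxylate
Product: 17 macrocycle-fused 5-alkyl-4-aryloxycyclohexane-1,3-dione (diastereomer mixture), via β-keto acid 16 (not isolated)
Conditions: 2 M NaOH, MeOH/THF, reflux; then HCl to pH 1, 70 °C
Reagents that add atoms: none
Why: Saponification of the ester while the ring is shielded as its dione enolate, then thermal decarboxylation of the β-keto acid through the cyclic six-membered transition state, the classical sequel to a Michael–Claisen annulation.

**Step 11**
Reactants: 17 macrocycle-fused 5-alkyl-4-aryloxycyclohexane-1,3-dione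
Product: 18 tri-O-methyl ether of the target (OMe on ring A and on B2 and B4)
Conditions: I2 (2 equiv), MeOH, reflux; aq. Na2S2O3
Reagents that add atoms: methanol (CO)
Why: Iodine–methanol aromatization, in which acid-catalysed formation of the methyl enol ethers, α-iodination and loss of HI should deliver the resorcinol dimethyl ether, while iodine does not substitute the aryl ethers under these acidic, reducing conditions.

**Step 12**
Reactants: 18 tri-O-methyl ether of the target
Product: 19 CNP0173380.0 (target)
Conditions: BBr3 (6 equiv), CH2Cl2, −78 °C to rt; then H2O
Reagents that add atoms: none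
Why: Lewis-acid ether cleavage, in which BBr3 binds each methoxy oxygen and bromide removes the methyl group by SN2, the diaryl ether having no sp3 C–O carbon to attack, and hydrolysis of the aryl borates frees the three phenols.

**Compound list**
1 | ω-pentadecalactone (oxacyclohexadecan-2-one) | O=C1CCCCCCCCCCCCCCO1 | starting material
2 | 15-bromopentadecanoic acid | OC(=O)CCCCCCCCCCCCCCBr | intermediate
3 | methyl 15-bromopentadecanoate | COC(=O)CCCCCCCCCCCCCCBr | intermediate
4 | 3-bromo-5-methoxyphenol | COc1cc(O)cc(Br)c1 | starting material
5 | 1-bromo-3-methoxy-5-(methoxymethoxy)benzene | COCOc1cc(Br)cc(OC)c1 | intermediate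
6 | (15-methoxy-15-oxopentadecyl)zinc bromide | COC(=O)CCCCCCCCCCCCCC[Zn]Br | intermediate
7 | methyl 15-[3-methoxy-5-(methoxymethoxy)phenyl]pentadecanoate | COC(=O)CCCCCCCCCCCCCCc1cc(OC)cc(OCOC)c1 | intermediate
8 | 15-[3-methoxy-5-(methoxymethoxy)phenyl]pentadecanal | O=CCCCCCCCCCCCCCCc1cc(OC)cc(OCOC)c1 | intermediate
9 | 3-(15,15-dimethoxypentadecyl)-5-methoxyphenol | COC(OC)CCCCCCCCCCCCCCc1cc(O)cc(OC)c1 | intermediate
10 | dimethyl (1-diazo-2-oxopropyl)phosphonate | COP(=O)(OC)C(=[N+]=[N-])C(C)=O | starting material
11 | dimethyl {1-[3-(15,15-dimethoxypentadecyl)-5-methoxyphenoxy]-2-oxopropyl}phosphonate (racemic) | COC(OC)CCCCCCCCCCCCCCc1cc(OC)cc(OC(C(C)=O)P(=O)(OC)OC)c1 | intermediate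
12 | dimethyl {1-[3-methoxy-5-(15-oxopentadecyl)phenoxy]-2-oxopropyl}phosphonate (racemic) | O=CCCCCCCCCCCCCCCc1cc(OC)cc(OC(C(C)=O)P(=O)(OC)OC)c1 | intermediate
13 | macrocyclic (Z)-α-aryloxy enone, 20-membered, acetyl on B1 | CC(=O)/C1=C/CCCCCCCCCCCCCCc2cc(OC)cc(c2)O1 | intermediate
14 | dimethyl malonate | COC(=O)CC(=O)OC | starting material
15 | macrocycle-fused methyl 2-alkyl-3-aryloxy-4,6-dioxocyclohexane-1-carboxylate (diastereomer mixture) | COC(=O)C1C(=O)CC(=O)C2Oc3cc(OC)cc(c3)CCCCCCCCCCCCCCC12 | intermediate
16 | corresponding β-keto acid (diastereomer mixture) | OC(=O)C1C(=O)CC(=O)C2Oc3cc(OC)cc(c3)CCCCCCCCCCCCCCC12 | intermediate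
17 | macrocycle-fused 5-alkyl-4-aryloxycyclohexane-1,3-dione (diastereomer mixture) | O=C1CC(=O)C2Oc3cc(OC)cc(c3)CCCCCCCCCCCCCCC2C1 | intermediate
18 | tri-O-methyl ether of the target | COc1cc2cc(c1)Oc1c(OC)cc(OC)cc1CCCCCCCCCCCCCC2 | intermediate
19 | CNP0173380.0 | Oc1cc2cc(c1)Oc1c(O)cc(O)cc1CCCCCCCCCCCCCC2 | target

**Step count.** Total: 12 steps. Longest linear sequence: 11 steps (steps 1 and 3–12 from ω-pentadecalactone; likewise steps 2–12 from 3-bromo-5-methoxyphenol).

**Steps most likely to fail**

Step 9. The captodative alkene may resist conjugate addition, or the adduct may revert faster than the Claisen closure, with base-induced deconjugation of the enone as a drain. The fallback sets out from 13 and replaces the reversible addition by a Lewis-acid-driven, irreversible one. Mukaiyama–Michael addition of 1-methoxy-1-(trimethylsilyloxy)ethene (TiCl4, CH2Cl2, −78 °C, with the metal chelated between the carbonyl and aryloxy oxygens) should give the macrocyclic δ-keto ester F1. Its intramolecular Claisen cyclisation (KOtBu, THF, 0 °C to rt), the known closure of 5-oxo esters to cyclohexane-1,3-diones, should return to the route at 17, bypassing 15 and step 10.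

Step 11. Acid released during the oxidation may cleave or reduce the α-aryloxy ketone C–O bond at B1 before ring B is aromatic. O-methylation may also stop part-way, which is harmless because step 12 removes every methyl ether. The fallback sets out from 17 and uses catalytic dehydrogenation in place of halogenation: Pd/C (10% Pd) in refluxing mesitylene under a nitrogen sweep should give the ring A methyl ether with a free ring B resorcinol F2. BBr3 as in step 12 then brings it back to the route at 19.

Step 6. The rhodium carbenoid may be diverted into carbene dimerisation or into attack on the electron-rich ring A or the acetal oxygens instead of O–H insertion. The fallback sets out from 9 and builds the same bond by ionic chemistry. O-alkylation of the phenol with (dimethoxyphosphoryl)methyl trifluoromethanesulfonate (Cs2CO3, MeCN) should give the aryloxymethylphosphonate F3. Its α-lithiation and acylation (LiN(iPr)2, 2.2 equiv, THF, −78 °C; N-methoxy-N-methylacetamide) returns to the route at 11.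

**Further compounds**
F1 | step 9 | macrocyclic δ-keto ester: methyl 2-(macrocyclyl)acetate with CH2CO2Me on B6 and H, OAr and acetyl on B1 (diastereomer mixture) | COC(=O)CC1CCCCCCCCCCCCCCc2cc(OC)cc(c2)OC1C(C)=O
F2 | step 11 | ring A mono-methyl ether of the target (free OH on B2 and B4) | COc1cc2cc(c1)Oc1c(O)cc(O)cc1CCCCCCCCCCCCCC2
F3 | step 6 | dimethyl {[3-(15,15-dimethoxypentadecyl)-5-methoxyphenoxy]methyl}phosphonate | COC(OC)CCCCCCCCCCCCCCc1cc(OC)cc(OCP(=O)(OC)OC)c1
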